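**Strategy.** The route rests on cutting the geranyl-type side chain at C1'–C2' and at the C3' methyl: the E-trisubstituted C2'=C3' olefin, one methylene (C1') away from the phloroglucinol ring, is read as a terminal alkyne plus a benzylic chloride. In one flask, zirconium-catalysed syn-methylalumination of an (R)-silyloxy enyne places the C3' methyl and fixes the E geometry, and nickel-catalysed coupling of the resulting alkenylalane with the chloromethyl arene forges C1'–C2'. The alkyne precursor already carries the C6' (R)-carbinol and the isopropenyl terminus; the arene precursor is the MOM-protected 3-chloromethyl benzophenone. A single acidic unmasking then delivers the target.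

Key step: step 9

Remark on the chemistry: side-chain atoms are numbered C1'–C8' from the ring; the carbinol carbon (C3 of the enynol, C6' of the target) is R in every intermediate, because the CIP order O > isopropenyl C > CH2 > H does not change along the route.

Step 1
Reactants: 1 pent-4-yn-1-ol
Product: 2 pent-4-ynal
Conditions: (COCl)2, DMSO, CH2Cl2, −78 °C; Et3N, −78 °C → rt
Reagents that add atoms: none
Why: Swern oxidation should stop at the aldehyde and leave the terminal alkyne untouched; the volatile aldehyde is kept as a concentrated solution and used at once.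

Step 2
Reactants: 2 pent-4-ynal; 3 isopropenylmagnesium bromide
Product: 4 (±)-2-methylhept-1-en-6-yn-3-ol
Conditions: THF, −78 → 0 °C; aq NH4Cl
Reagents that add atoms: none
Why: Grignard 1,2-addition to an unhindered aldehyde is much faster at low temperature than deprotonation of the alkyne C–H; the carbinol centre forms without control (racemate) and is resolved in step 3.

Step 3
Reactants: 4 (±)-2-methylhept-1-en-6-yn-3-ol
Product: 5 (3R)-2-methylhept-1-en-6-yn-3-ol
Conditions: Ti(Oi-Pr)4 (cat.), L-(+)-DIPT, t-BuOOH (0.6 equiv), 4 Å MS, CH2Cl2, −20 °C
Reagents that add atoms: none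
Why: Sharpless kinetic resolution: the titanium–L-(+)-tartrate catalyst should epoxidise the S enantiomer of this 2-substituted secondary allylic alcohol much faster, so the R alcohol is recovered enantioenriched when conversion is taken slightly past one half; the tartrate ligand thus selects the stereocentre.

Step 4
Reactants: 5 (3R)-2-methylhept-1-en-6-yn-3-ol
Product: 6 tert-butyldimethyl{[(3R)-2-methylhept-1-en-6-yn-3-yl]oxy}silane
Conditions: TBSCl, imidazole, DMF, rt
Reagents that add atoms: tert-butyldimethylsilyl chloride, CC(C)(C)[Si](C)(C)Cl
Why: Standard O-silylation; the ether masks the alcohol against Me3Al and no bond to the stereocentre is touched.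

Step 5
Reactants: 7 2,4,6-trihydroxybenzophenone
Product: 9 3-benzoyl-2,4,6-trihydroxybenzaldehyde, via aryl iminium chloride 8 (not isolated)
Conditions: POCl3 (1.1 equiv), DMF, EtOAc, 0 °C → rt; H2O, 60 °C
Reagents that add atoms: N,N-dimethylformamide, CN(C)C=O (formyl carbon of 9, Me2N=CH unit of 8); water, O (aldehyde oxygen of 9); phosphoryl chloride, O=P(Cl)(Cl)Cl (chloride counter-ion of 8)
Why: Vilsmeier–Haack formylation: the chloroiminium ion should attack one of the two equivalent free positions (C3/C5) of the activated phloroglucinol ring; the benzophenone has no enolisable position, and one equivalent of reagent plus the deactivating first formyl group limits double formylation.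

Step 6
Reactants: 9 3-benzoyl-2,4,6-trihydroxybenzaldehyde
Product: 10 3-benzoyl-2,4,6-tris(methoxymethoxy)benzaldehyde
Conditions: NaH, MOMCl, DMF, 0 °C → rt
Reagents that add atoms: chloromethyl methyl ether, COCCl
Why: Williamson-type O-alkylation of the sodium phenoxides with a hard, oxocarbenium-like electrophile; NaH in DMF is chosen because all three hydroxyls are hydrogen-bonded to a carbonyl group.

Step 7
Reactants: 10 3-benzoyl-2,4,6-tris(methoxymethoxy)benzaldehyde
Product: 11 [3-(hydroxymethyl)-2,4,6-tris(methoxymethoxy)phenyl](phenyl)methanone
Conditions: NaBH4 (0.5 equiv), EtOH/THF, −40 → −10 °C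
Reagents that add atoms: none
Why: Chemoselective borohydride reduction: the aldehyde should be reduced far faster than the diaryl ketone, which is flanked by two ortho substituents and twisted out of conjugation; MOM ethers are inert to hydride.

Step 8
Reactants: 11 [3-(hydroxymethyl)-2,4,6-tris(methoxymethoxy)phenyl](phenyl)methanone
Product: 13 [3-(chloromethyl)-2,4,6-tris(methoxymethoxy)phenyl](phenyl)methanone, via benzylic mesylate 12 (not isolated)
Conditions: MsCl, i-Pr2NEt, LiCl, THF, 0 °C
Reagents that add atoms: methanesulfonyl chloride, CS(=O)(=O)Cl (mesyl group of 12); lithium chloride, [Li+].[Cl-] (chlorine of 13)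
Why: Mesylation with in-situ chloride displacement (Collington–Meyers type) should convert the electron-rich benzylic alcohol under buffered, non-acidic conditions that spare the MOM acetals; because trialkoxybenzyl chlorides ionise easily, 13 is worked up cold, not chromatographed and used the same day.

Step 9
Reactants: 6 tert-butyldimethyl{[(3R)-2-methylhept-1-en-6-yn-3-yl]oxy}silane; 13 [3-(chloromethyl)-2,4,6-tris(methoxymethoxy)phenyl](phenyl)methanone; 14 trimethylaluminium
Product: 16 {3-[(2E,6R)-6-(tert-butyldimethylsilyloxy)-3,7-dimethylocta-2,7-dien-1-yl]-2,4,6-tris(methoxymethoxy)phenyl}(phenyl)methanone, via (E)-alkenyldimethylalane 15 (not isolated)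
Conditions: 6, Me3Al (2.0 equiv), Cp2ZrCl2 (0.25 equiv), CH2Cl2, 0 °C → rt; volatiles (excess Me3Al) removed in vacuo, THF; then 13, Ni(0) [NiCl2(PPh3)2 + 2 n-BuLi, 5 mol %], THF, 0 °C → rt
Reagents that add atoms: none
Why: Cp2ZrCl2 and Me3Al give an electrophilic Zr–CH3 species that inserts the terminal alkyne of 6 through a four-centre syn transition state, methyl going to the substituted carbon (future C3') and metal to the terminal carbon (future C2'); exchange to aluminium gives the (E)-alkenylalane 15, and Ni(0) then inserts into the benzylic C–Cl bond of 13, takes over the alkenyl group from aluminium and reductively eliminates to join C1' to C2' with the olefin geometry retained. The closest known reaction type is the Negishi zirconium-catalysed methylalumination of terminal alkynes followed by nickel- or palladium-catalysed coupling of the alkenylalane with a polyalkoxybenzyl chloride. No ring is closed and no stereocentre is created; the C6' carbinol of 6 lies three atoms from the reacting alkyne and is carried through unchanged as its silyl ether. Regio- and E-selectivity are needed and follow from the syn addition with methyl on the internal carbon, while chemoselectivity for the alkyne over the isopropenyl group is secured because a 1,1-disubstituted alkene does not insert into the zirconocene under these conditions. Attack of methylaluminium on the ketone or the MOM acetals of 13 should be avoided by stripping the excess Me3Al before 13 is added, by the coordinating THF and by the doubly ortho-flanked, twisted carbonyl, and alkenyl transfers in preference to methyl. As C1' enters as an sp3 electrophile already bonded to the ring, the linear chain cannot transpose and the phenol oxygens never meet an alkylating agent.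

Step 10
Reactants: 16 {3-[(2E,6R)-6-(tert-butyldimethylsilyloxy)-3,7-dimethylocta-2,7-dien-1-yl]-2,4,6-tris(methoxymethoxy)phenyl}(phenyl)methanone
Product: 17 {2,4,6-trihydroxy-3-[(2E,6R)-6-hydroxy-3,7-dimethylocta-2,7-dien-1-yl]phenyl}(phenyl)methanone
Conditions: HCl (ca. 1 M in MeOH), THF, 0 °C → rt; NaHCO3 quench
Reagents that add atoms: none
Why: Acid-catalysed methanolysis should cleave the three aryl MOM acetals and the secondary TBS ether in one flask; dilute acid at or below room temperature with prompt buffering is chosen so that the C2'=C3' olefin is not protonated (chroman closure onto an ortho phenol) and the allylic C6' carbinol is not ionised, so its R configuration is kept.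

**Compound list**

1 | pent-4-yn-1-ol | C#CCCCO | starting material
2 | pent-4-ynal | C#CCCC=O | intermediate
3 | isopropenylmagnesium bromide | C=C(C)[Mg]Br | starting material
4 | (±)-2-methylhept-1-en-6-yn-3-ol | C=C(C)C(O)CCC#C | intermediate
5 | (3R)-2-methylhept-1-en-6-yn-3-ol | C=C(C)[C@H](O)CCC#C | intermediate
6 | tert-butyldimethyl{[(3R)-2-methylhept-1-en-6-yn-3-yl]oxy}silane | C=C(C)[C@H](O[Si](C)(C)C(C)(C)C)CCC#C | intermediate
7 | 2,4,6-trihydroxybenzophenone | O=C(c1ccccc1)c1c(O)cc(O)cc1O | starting material
8 | N-[(3-benzoyl-2,4,6-trihydroxyphenyl)methylidene]-N-methylmethanaminium chloride | C[N+](C)=Cc1c(O)cc(O)c(C(=O)c2ccccc2)c1O.[Cl-] | intermediate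
9 | 3-benzoyl-2,4,6-trihydroxybenzaldehyde | O=Cc1c(O)cc(O)c(C(=O)c2ccccc2)c1O | intermediate
10 | 3-benzoyl-2,4,6-tris(methoxymethoxy)benzaldehyde | COCOc1cc(OCOC)c(C(=O)c2ccccc2)c(OCOC)c1C=O | intermediate
11 | [3-(hydroxymethyl)-2,4,6-tris(methoxymethoxy)phenyl](phenyl)methanone | COCOc1cc(OCOC)c(C(=O)c2ccccc2)c(OCOC)c1CO | intermediate
12 | [3-benzoyl-2,4,6-tris(methoxymethoxy)phenyl]methyl methanesulfonate | COCOc1cc(OCOC)c(C(=O)c2ccccc2)c(OCOC)c1COS(C)(=O)=O | intermediate
13 | [3-(chloromethyl)-2,4,6-tris(methoxymethoxy)phenyl](phenyl)methanone | COCOc1cc(OCOC)c(C(=O)c2ccccc2)c(OCOC)c1CCl | intermediate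
14 | trimethylaluminium | C[Al](C)C | starting material
15 | [(1E,5R)-5-(tert-butyldimethylsilyloxy)-2,6-dimethylhepta-1,6-dien-1-yl]dimethylalane | C=C(C)[C@H](O[Si](C)(C)C(C)(C)C)CC/C(C)=C/[Al](C)C | intermediate
16 | {3-[(2E,6R)-6-(tert-butyldimethylsilyloxy)-3,7-dimethylocta-2,7-dien-1-yl]-2,4,6-tris(methoxymethoxy)phenyl}(phenyl)methanone | C=C(C)[C@H](O[Si](C)(C)C(C)(C)C)CC/C(C)=C/Cc1c(OCOC)cc(OCOC)c(C(=O)c2ccccc2)c1OCOC | intermediate
17 | {2,4,6-trihydroxy-3-[(2E,6R)-6-hydroxy-3,7-dimethylocta-2,7-dien-1-yl]phenyl}(phenyl)methanone | C=C(C)[C@H](O)CC/C(C)=C/Cc1c(O)cc(O)c(C(=O)c2ccccc2)c1O | target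

**Totals**

Total step count: 10.
Longest linear sequence: 6 steps (7 → 9 → 10 → 11 → 13 → 16 → 17; the alkyne branch 1 → 2 → 4 → 5 → 6 → 16 → 17 is equally long).

**Steps most likely to fail**

1. Step 9. What may go wrong: methyl transfer from residual methylalanes to the benzophenone carbonyl, or Lewis-acid opening of the MOM acetals, before the coupling turns over. Transmetalation may also be slow enough that the chloride ionises and decomposes, and a minor regioisomeric carbometalation product cannot be removed at the alane stage. Fallback (aluminium is removed before the arene fragment appears, and the polarity of the sp3–sp2 coupling is reversed): the fallback sets out from alane 15, made from 6 as in the first half of step 9. Iodinolysis (I2, THF, −30 → 0 °C) should give tert-butyl{[(3R,6E)-7-iodo-2,6-dimethylhepta-1,6-dien-3-yl]oxy}dimethylsilane F1, which can be purified. Chloride 13 is converted by direct zinc insertion (Zn dust, LiCl, THF, rt) into [3-benzoyl-2,4,6-tris(methoxymethoxy)benzyl]zinc chloride F2, a reagent type that tolerates ketones. Palladium-catalysed Negishi coupling of F2 with F1 (Pd(OAc)2/SPhos, THF, rt) comes back to the route at 16.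

2. Step 8. What may go wrong: ionisation of the mesylate or chloride, assisted by the three alkoxy donors, followed by capture by an ortho MOM oxygen, hydrolysis or self-alkylation during work-up and storage. Fallback (a halide-free, much less ionisable benzylic electrophile and a boron instead of an aluminium nucleophile): the fallback sets out from alcohol 11. Diethyl chlorophosphate and pyridine (CH2Cl2, 0 °C) should give [3-benzoyl-2,4,6-tris(methoxymethoxy)phenyl]methyl diethyl phosphate F3, which can be chromatographed. Alane 15 is quenched with 2-methoxy-4,4,5,5-tetramethyl-1,3,2-dioxaborolane to give tert-butyl{[(3R,6E)-2,6-dimethyl-7-(4,4,5,5-tetramethyl-1,3,2-dioxaborolan-2-yl)hepta-1,6-dien-3-yl]oxy}dimethylsilane F4. Suzuki–Miyaura coupling of F3 with F4 (Pd(OAc)2, PPh3, K3PO4, toluene, 90 °C) comes back to the route at 16. This coupling type is established for benzylic phosphates with arylboronic acids; its use with an alkenylboronate is an extension.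

3. Step 10. What may go wrong: acid-promoted addition of an ortho phenol to the C2'=C3' olefin (chroman ring closure), or solvolysis of the allylic carbinol, before the slowest groups (the MOM ether para to the carbonyl and the silyl ether) are gone. Fallback (the two unmaskings are separated and Brønsted acid is avoided): the fallback sets out from 16. TBAF in THF at 0 °C should give {3-[(2E,6R)-6-hydroxy-3,7-dimethylocta-2,7-dien-1-yl]-2,4,6-tris(methoxymethoxy)phenyl}(phenyl)methanone F5. The aryl MOM ethers are then cleaved by Lewis-acid activation with thiol capture of the methoxymethyl group (ZnBr2, n-PrSH, CH2Cl2, 0 °C, short contact time), which comes back to the route at 17.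

**Further compounds**

F1 | step 9 | tert-butyl{[(3R,6E)-7-iodo-2,6-dimethylhepta-1,6-dien-3-yl]oxy}dimethylsilane | C=C(C)[C@H](O[Si](C)(C)C(C)(C)C)CC/C(C)=C/I
F2 | step 9 | [3-benzoyl-2,4,6-tris(methoxymethoxy)benzyl]zinc chloride | COCOc1cc(OCOC)c(C(=O)c2ccccc2)c(OCOC)c1C[Zn]Cl
F3 | step 8 | [3-benzoyl-2,4,6-tris(methoxymethoxy)phenyl]methyl diethyl phosphate | COCOc1cc(OCOC)c(C(=O)c2ccccc2)c(OCOC)c1COP(=O)(OCC)OCC
F4 | step 8 | tert-butyl{[(3R,6E)-2,6-dimethyl-7-(4,4,5,5-tetramethyl-1,3,2-dioxaborolan-2-yl)hepta-1,6-dien-3-yl]oxy}dimethylsilane | C=C(C)[C@H](O[Si](C)(C)C(C)(C)C)CC/C(C)=C/B1OC(C)(C)C(C)(C)O1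
F5 | step 10 | {3-[(2E,6R)-6-hydroxy-3,7-dimethylocta-2,7-dien-1-yl]-2,4,6-tris(methoxymethoxy)phenyl}(phenyl)methanone | C=C(C)[C@H](O)CC/C(C)=C/Cc1c(OCOC)cc(OCOC)c(C(=O)c2ccccc2)c1OCOC
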